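**Plan**

- Retrosynthesis: remove the three silyl groups, cut the aryl–vinyl bond of the stilbene at C5 (Mizoroki–Heck, aryl bromide + styrene), and take CH2OH back to CO2Me.
- Enabling feature: C3 of the dihydrofuran ring carries a one-carbon substituent and is bonded to ring A carbon C3a, which lies ortho to the ring oxygen. This C3a–C3(–C) array is the trace of a 1,2-aryl shift, so the ester carbon is put back between C3 and C3a to give a flavanone (chroman-4-one) whose C4 carbonyl becomes the exocyclic carbon.
- The flavanone is cut at C2–aryl (arylboronic acid + 6-bromo-8-methoxychromone), and the chromone at O1–C2/C2–C3 back to an o-hydroxyacetophenone.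
- Forward order: ring A with the pyranone ring (chromone), then the C2–aryl bond, then contraction of the six-membered pyranone ring to the five-membered dihydrofuran ring with excision of C4 as CO2Me, then reduction, stilbene coupling and desilylation.
- Stereochemistry: C2 (R) from the ligand-controlled conjugate addition; C3 from the contraction itself (anti iodination, migration with inversion, trans ester); the E alkene from syn insertion and syn β-hydride elimination.

Key step: step 6

Remark on the chemistry: (S)-t-BuPyOx is assumed to deliver the aryl group to the chromone face that corresponds to the one attacked in carbocyclic enones, which gives the (R)-flavanone; with the opposite sense, (R)-t-BuPyOx would be used. Compounds 1, 5 and 18 are taken as commercial.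

**Route**

Step 1
Reactants: 1 1-(2-hydroxy-3-methoxyphenyl)ethan-1-one
Product: 2 1-(5-bromo-2-hydroxy-3-methoxyphenyl)ethan-1-one
Conditions: NBS, MeCN, 0 °C to rt
Reagents that add atoms: N-bromosuccinimide, O=C1CCC(=O)N1Br
Why: Electrophilic aromatic bromination; the free phenol directs para and the acetyl group meta, both to C5, the only open position activated by the hydroxyl group.

Step 2
Reactants: 2 1-(5-bromo-2-hydroxy-3-methoxyphenyl)ethan-1-one
Product: 4 6-bromo-8-methoxy-4H-chromen-4-one, via enaminone 3 (not isolated)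
Conditions: Me2NCH(OMe)2, toluene, 100 °C; then conc. HCl, CH2Cl2, 40 °C
Reagents that add atoms: N,N-dimethylformamide dimethyl acetal, COC(OC)N(C)C
Why: Condensation of the methyl ketone with the amide acetal gives the enaminone, and acid then drives conjugate addition of the phenol and loss of dimethylamine (addition–elimination, the standard enaminone chromone synthesis); no stereocentre is formed.

Step 3
Reactants: 5 4-bromo-2-methoxyphenol
Product: 6 (4-bromo-2-methoxyphenoxy)tri(propan-2-yl)silane
Conditions: TIPSCl, imidazole, DMF, rt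
Reagents that add atoms: chlorotri(propan-2-yl)silane, CC(C)[Si](Cl)(C(C)C)C(C)C
Why: Imidazole-promoted phenol silylation; the bulky TIPS ether is chosen because it should survive the organolithium, the aqueous palladium catalysis, the acidic key step and the hydride, and fall to fluoride at the end.

Step 4
Reactants: 6 (4-bromo-2-methoxyphenoxy)tri(propan-2-yl)silane
Product: 9 [3-methoxy-4-(triisopropylsilyloxy)phenyl]boronic acid, via aryllithium 7 (not isolated), via lithium arylborate 8 (not isolated)
Conditions: n-BuLi, THF, −78 °C; B(OiPr)3, −78 °C to rt; 1 M HCl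
Reagents that add atoms: triisopropyl borate, CC(C)OB(OC(C)C)OC(C)C; water, O
Why: Bromine–lithium exchange, borate formation and hydrolysis (standard arylboronic acid synthesis); the silyl ether is inert to n-BuLi at −78 °C and there is no leaving group ortho to the lithiated carbon.

Step 5
Reactants: 4 6-bromo-8-methoxy-4H-chromen-4-one; 9 [3-methoxy-4-(triisopropylsilyloxy)phenyl]boronic acid
Product: 10 (2R)-6-bromo-8-methoxy-2-[3-methoxy-4-(triisopropylsilyloxy)phenyl]-2,3-dihydro-4H-chromen-4-one
Conditions: Pd(OCOCF3)2 (5 mol%), (S)-t-BuPyOx (6 mol%), NH4PF6 (30 mol%), H2O (5 equiv), ClCH2CH2Cl, 60 °C, air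
Reagents that add atoms: none
Why: Catalytic asymmetric conjugate addition of an arylboronic acid to a chromone with a cationic divalent palladium/pyridine-oxazoline catalyst: aryl transfer to palladium, enantioface-selective insertion of the C2=C3 bond and protonolysis of the palladium enolate should set C2 as R under ligand control, and because the cycle stays at divalent palladium the aryl bromide should not be engaged.

Step 6
Reactants: 10 (2R)-6-bromo-8-methoxy-2-[3-methoxy-4-(triisopropylsilyloxy)phenyl]-2,3-dihydro-4H-chromen-4-one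
Product: 15 methyl (2R,3R)-5-bromo-7-methoxy-2-[3-methoxy-4-(triisopropylsilyloxy)phenyl]-2,3-dihydro-1-benzofuran-3-carboxylate, via dimethyl ketal 11 (not isolated), via enol ether 12 (not isolated), via trans λ3-iodane 13 (not isolated), via orthoester 14 (not isolated)
Conditions: PhI(OAc)2 (1.2 equiv), conc. H2SO4 (cat.), HC(OMe)3, 0 °C to rt; then H2O
Reagents that add atoms: trimethyl orthoformate, COC(OC)OC; water, O
Why: Under H2SO4 in HC(OMe)3 the ketone is converted through ketal 11 into enol ether 12; PhI(OAc)2 (trivalent iodine) then adds to C3 on the face opposite the C2 aryl group while methanol caps C4, giving the 2,3-trans λ3-iodane 13, whose pseudo-equatorial C3–I bond lies antiperiplanar to the C4–C4a ring bond. Reductive loss of iodobenzene is assisted by a 1,2-shift of ring A carbon C4a from C4 to C3 through a phenonium-type bridged ion, which pushes C4 out of the ring as a dimethoxycarbenium ion, held as orthoester 14 and hydrolysed to the methyl ester on work-up. The closest known reaction type is the trivalent-iodine (or trivalent-thallium) oxidative rearrangement of flavanones and chroman-4-ones to 2,3-dihydrobenzofuran-3-carboxylates, a semipinacol-like 1,2-aryl shift. The five-membered ring is closed at C3–C4a by intramolecular backside displacement at C3 (3-exo-tet attack of the arene ipso carbon, then cleavage of the old C4–C4a bond of the spiro bridge), a net six-to-five ring contraction. C2 is untouched and keeps the R configuration from step 5, while C3 is set by substrate control: iodination anti to the aryl group followed by inversion at C3 places the ester trans to the aryl group, which is also the more stable epimer of this enolisable centre. The step needs migration of C4a in preference to the C2 aryl group (isoflavone pathway) and to loss of H (flavone pathway); the antiperiplanar ring bond, the ortho ring oxygen that stabilises the bridged ion, and the equatorial 2-aryl group lying gauche to the C–I bond should secure this.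

Step 7
Reactants: 15 methyl (2R,3R)-5-bromo-7-methoxy-2-[3-methoxy-4-(triisopropylsilyloxy)phenyl]-2,3-dihydro-1-benzofuran-3-carboxylate
Product: 17 [(2R,3S)-5-bromo-7-methoxy-2-[3-methoxy-4-(triisopropylsilyloxy)phenyl]-2,3-dihydro-1-benzofuran-3-yl]methanol, via aldehyde 16 (not isolated)
Conditions: DIBAL-H (3 equiv), CH2Cl2, −78 to 0 °C; aq. Rochelle salt
Reagents that add atoms: none
Why: Ester-to-primary-alcohol reduction with DIBAL-H; the Lewis-acidic, non-basic hydride should avoid enolisation and E1cB opening at C3, leave the aryl bromide and silyl ether alone, and touch neither stereocentre (the C3 descriptor changes from R to S only through CIP ranking).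

Step 8
Reactants: 18 3,5-dihydroxybenzaldehyde
Product: 19 3,5-bis(tert-butyldimethylsilyloxy)benzaldehyde
Conditions: TBSCl, imidazole, DMF, rt
Reagents that add atoms: tert-butyl(chloro)dimethylsilane, CC(C)(C)[Si](C)(C)Cl
Why: Standard imidazole-promoted silylation of both phenols, giving ethers that leave with the TIPS group in the last step.

Step 9
Reactants: 19 3,5-bis(tert-butyldimethylsilyloxy)benzaldehyde
Product: 21 1-ethenyl-3,5-bis(tert-butyldimethylsilyloxy)benzene, via oxaphosphetane 20 (not isolated)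
Conditions: Ph3PCH3Br, KOtBu, THF, 0 °C; then 19, 0 °C to rt
Reagents that add atoms: methyltriphenylphosphonium bromide, C[P+](c1ccccc1)(c1ccccc1)c1ccccc1.[Br-]
Why: Wittig methylenation of an aromatic aldehyde with the preformed non-stabilised ylide, which aryl silyl ethers should tolerate when no excess alkoxide is present.

Step 10
Reactants: 17 [(2R,3S)-5-bromo-7-methoxy-2-[3-methoxy-4-(triisopropylsilyloxy)phenyl]-2,3-dihydro-1-benzofuran-3-yl]methanol; 21 1-ethenyl-3,5-bis(tert-butyldimethylsilyloxy)benzene
Product: 22 [(2R,3S)-5-[(E)-2-[3,5-bis(tert-butyldimethylsilyloxy)phenyl]ethenyl]-7-methoxy-2-[3-methoxy-4-(triisopropylsilyloxy)phenyl]-2,3-dihydro-1-benzofuran-3-yl]methanol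
Conditions: Pd2(dba)3 (2.5 mol%), [HP(t-Bu)3]BF4 (6 mol%), Cy2NMe, 1,4-dioxane, 80 °C
Reagents that add atoms: none
Why: Mizoroki–Heck reaction: oxidative addition of the electron-rich aryl bromide to zerovalent palladium bearing P(t-Bu)3, syn insertion of the styrene at its terminal carbon and syn β-hydride elimination should give the (E)-stilbene, and the mild amine base should leave the silyl ethers, the free alcohol and both stereocentres untouched.

Step 11
Reactants: 22 [(2R,3S)-5-[(E)-2-[3,5-bis(tert-butyldimethylsilyloxy)phenyl]ethenyl]-7-methoxy-2-[3-methoxy-4-(triisopropylsilyloxy)phenyl]-2,3-dihydro-1-benzofuran-3-yl]methanol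
Product: 23 gnetofuran A
Conditions: Bu4NF (3.5 equiv), AcOH (3.5 equiv), THF, 0 °C to rt
Reagents that add atoms: none
Why: Fluoride-mediated cleavage of the three aryl silyl ethers; acetic acid buffers the phenoxides so that the 4-hydroxybenzylic C2–O bond should not open to a quinone methide and C2 should not epimerise.

**Compound list**

1 | 1-(2-hydroxy-3-methoxyphenyl)ethan-1-one | CC(=O)c1cccc(OC)c1O | starting material
2 | 1-(5-bromo-2-hydroxy-3-methoxyphenyl)ethan-1-one | CC(=O)c1cc(Br)cc(OC)c1O | intermediate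
3 | (E)-1-(5-bromo-2-hydroxy-3-methoxyphenyl)-3-(dimethylamino)prop-2-en-1-one (enaminone) | CN(C)/C=C/C(=O)c1cc(Br)cc(OC)c1O | intermediate
4 | 6-bromo-8-methoxy-4H-chromen-4-one | O=c1ccoc2c(OC)cc(Br)cc12 | intermediate
5 | 4-bromo-2-methoxyphenol | COc1cc(Br)ccc1O | starting material
6 | (4-bromo-2-methoxyphenoxy)tri(propan-2-yl)silane | COc1cc(Br)ccc1O[Si](C(C)C)(C(C)C)C(C)C | intermediate
7 | [3-methoxy-4-(triisopropylsilyloxy)phenyl]lithium | COc1cc([Li])ccc1O[Si](C(C)C)(C(C)C)C(C)C | intermediate
8 | lithium [3-methoxy-4-(triisopropylsilyloxy)phenyl]tri(propan-2-yloxy)borate | COc1cc([B-](OC(C)C)(OC(C)C)OC(C)C)ccc1O[Si](C(C)C)(C(C)C)C(C)C.[Li+] | intermediate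
9 | [3-methoxy-4-(triisopropylsilyloxy)phenyl]boronic acid | COc1cc(B(O)O)ccc1O[Si](C(C)C)(C(C)C)C(C)C | intermediate
10 | (2R)-6-bromo-8-methoxy-2-[3-methoxy-4-(triisopropylsilyloxy)phenyl]-2,3-dihydro-4H-chromen-4-one | COc1cc([C@@H]2Oc3c(OC)cc(Br)cc3C(=O)C2)ccc1O[Si](C(C)C)(C(C)C)C(C)C | intermediate
11 | (2R)-6-bromo-4,4,8-trimethoxy-2-[3-methoxy-4-(triisopropylsilyloxy)phenyl]-3,4-dihydro-2H-chromene (dimethyl ketal) | COc1cc([C@@H]2Oc3c(OC)cc(Br)cc3C(OC)(OC)C2)ccc1O[Si](C(C)C)(C(C)C)C(C)C | intermediate
12 | (2R)-6-bromo-4,8-dimethoxy-2-[3-methoxy-4-(triisopropylsilyloxy)phenyl]-2H-chromene (enol ether) | COc1cc([C@@H]2Oc3c(OC)cc(Br)cc3C(OC)=C2)ccc1O[Si](C(C)C)(C(C)C)C(C)C | intermediate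
13 | 2,3-trans-3-[acetoxy(phenyl)-λ3-iodanyl]-6-bromo-4,4,8-trimethoxy-2-[3-methoxy-4-(triisopropylsilyloxy)phenyl]-3,4-dihydro-2H-chromene; aryl at C2 and iodine at C3 on opposite faces (2S,3S by CIP rank, C2 spatially unchanged) | COc1cc([C@@H]2Oc3c(OC)cc(Br)cc3C(OC)(OC)[C@H]2I(OC(C)=O)c4ccccc4)ccc1O[Si](C(C)C)(C(C)C)C(C)C | intermediate
14 | (2R,3R)-5-bromo-7-methoxy-2-[3-methoxy-4-(triisopropylsilyloxy)phenyl]-3-(trimethoxymethyl)-2,3-dihydro-1-benzofuran (orthoester) | COc1cc([C@@H]2Oc3c(OC)cc(Br)cc3[C@H]2C(OC)(OC)OC)ccc1O[Si](C(C)C)(C(C)C)C(C)C | intermediate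
15 | methyl (2R,3R)-5-bromo-7-methoxy-2-[3-methoxy-4-(triisopropylsilyloxy)phenyl]-2,3-dihydro-1-benzofuran-3-carboxylate (2,3-trans) | COc1cc([C@@H]2Oc3c(OC)cc(Br)cc3[C@H]2C(=O)OC)ccc1O[Si](C(C)C)(C(C)C)C(C)C | intermediate
16 | (2R,3R)-5-bromo-7-methoxy-2-[3-methoxy-4-(triisopropylsilyloxy)phenyl]-2,3-dihydro-1-benzofuran-3-carbaldehyde | COc1cc([C@@H]2Oc3c(OC)cc(Br)cc3[C@H]2C=O)ccc1O[Si](C(C)C)(C(C)C)C(C)C | intermediate
17 | [(2R,3S)-5-bromo-7-methoxy-2-[3-methoxy-4-(triisopropylsilyloxy)phenyl]-2,3-dihydro-1-benzofuran-3-yl]methanol | COc1cc([C@@H]2Oc3c(OC)cc(Br)cc3[C@H]2CO)ccc1O[Si](C(C)C)(C(C)C)C(C)C | intermediate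
18 | 3,5-dihydroxybenzaldehyde | O=Cc1cc(O)cc(O)c1 | starting material
19 | 3,5-bis(tert-butyldimethylsilyloxy)benzaldehyde | O=Cc1cc(O[Si](C)(C)C(C)(C)C)cc(O[Si](C)(C)C(C)(C)C)c1 | intermediate
20 | 4-[3,5-bis(tert-butyldimethylsilyloxy)phenyl]-2,2,2-triphenyl-1,2λ5-oxaphosphetane (racemic) | C1(c2cc(O[Si](C)(C)C(C)(C)C)cc(O[Si](C)(C)C(C)(C)C)c2)CP(c2ccccc2)(c2ccccc2)(c2ccccc2)O1 | intermediate
21 | 1-ethenyl-3,5-bis(tert-butyldimethylsilyloxy)benzene | C=Cc1cc(O[Si](C)(C)C(C)(C)C)cc(O[Si](C)(C)C(C)(C)C)c1 | intermediate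
22 | [(2R,3S)-5-[(E)-2-[3,5-bis(tert-butyldimethylsilyloxy)phenyl]ethenyl]-7-methoxy-2-[3-methoxy-4-(triisopropylsilyloxy)phenyl]-2,3-dihydro-1-benzofuran-3-yl]methanol | COc1cc([C@@H]2Oc3c(OC)cc(/C=C/c4cc(O[Si](C)(C)C(C)(C)C)cc(O[Si](C)(C)C(C)(C)C)c4)cc3[C@H]2CO)ccc1O[Si](C(C)C)(C(C)C)C(C)C | intermediate
23 | gnetofuran A, 5-[(E)-2-[(2R,3S)-2-(4-hydroxy-3-methoxyphenyl)-3-(hydroxymethyl)-7-methoxy-2,3-dihydro-1-benzofuran-5-yl]ethenyl]benzene-1,3-diol | COc1cc([C@@H]2Oc3c(OC)cc(/C=C/c4cc(O)cc(O)c4)cc3[C@H]2CO)ccc1O | target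

**Step count**

Total: 11 steps. Longest linear sequence: 7 steps (steps 1, 2, 5, 6, 7, 10, 11).

**Steps most likely to fail**

Step 6. The electron-rich C2 aryl group may migrate in competition with ring A (isoflavone formation), or the iodane may lose H to give the flavone. The acid may also strip the TIPS group so that the freed phenol is oxidised, or open the ring at C2 and erode the enantiomeric purity. Fallback, from 10 back to 15, keeping the ring contraction but through a carbene: 10 would be enolised at −78 °C (LiHMDS, THF) and trifluoroacetylated with CF3CO2CH2CF3 to the 3-trifluoroacetyl flavanone F1. Detrifluoroacetylative diazo transfer (MsN3, Et3N, H2O, MeCN) would give the 3-diazoflavanone F2. Irradiation at 365 nm in MeOH would trigger a photochemical Wolff rearrangement in which the same ring A carbon migrates to C3, giving the ring-contracted ketene F3, trapped by methanol as the ester. Any cis ester F4 formed by kinetic protonation anti to the aryl group would be equilibrated to the trans ester 15 with NaOMe in MeOH at 0 °C.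

Step 5. Enantioface selection may be poor with this electron-rich boronic acid, protodeboronation may outrun aryl transfer, or reduction of the catalyst to zerovalent palladium may start cross-coupling at the C–Br bond. Fallback, from 6 and 2 back to 10, building the heterocycle by oxa-Michael closure and resolving it: 6 would be lithiated as in step 4 and quenched with DMF to give 3-methoxy-4-(triisopropylsilyloxy)benzaldehyde F5. Pyrrolidine-promoted Claisen–Schmidt condensation of F5 with 2 in MeOH would give the 2'-hydroxychalcone F6, which is cyclised (NaOAc, EtOH, reflux) to the racemic flavanone F7. Kinetic resolution by asymmetric transfer hydrogenation (the enantiomer of RhCl(Cp*)(TsDPEN) that reduces the (S)-ketone faster, HCO2H/Et3N, EtOAc) would convert the (S)-enantiomer into the cis-flavan-4-ol F8 and leave (R)-flavanone 10, separable by chromatography.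

Step 10. Insertion may occur with the wrong regiochemistry (1,1-diarylethene), the alkene geometry may erode, or oxidative addition to the electron-rich bromide may be slow and lead to reductive debromination. Fallback, from 19 and 17 back to 22, fixing the alkene geometry before the C–C coupling: boron-Wittig olefination of 19 with CH2(Bpin)2 and LiTMP (THF, −78 °C to rt) would give the (E)-alkenyl boronate F9. Suzuki–Miyaura coupling of F9 with 17 (PdCl2(dppf), K3PO4, 1,4-dioxane/H2O, 60 °C) would give 22.

**Further compounds**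

F1 | step 6 | (2R)-6-bromo-8-methoxy-2-[3-methoxy-4-(triisopropylsilyloxy)phenyl]-3-(trifluoroacetyl)-2,3-dihydro-4H-chromen-4-one (C3 epimers and enol form; aryl-bearing centre spatially as in 10) | COc1cc([C@@H]2Oc3c(OC)cc(Br)cc3C(=O)C2C(=O)C(F)(F)F)ccc1O[Si](C(C)C)(C(C)C)C(C)C
F2 | step 6 | 6-bromo-3-diazo-8-methoxy-2-[3-methoxy-4-(triisopropylsilyloxy)phenyl]-2,3-dihydro-4H-chromen-4-one (aryl-bearing centre spatially as in 10) | COc1cc([C@@H]2Oc3c(OC)cc(Br)cc3C(=O)C2=[N+]=[N-])ccc1O[Si](C(C)C)(C(C)C)C(C)C
F3 | step 6 | [5-bromo-7-methoxy-2-[3-methoxy-4-(triisopropylsilyloxy)phenyl]-1-benzofuran-3(2H)-ylidene]methanone (ketene; aryl-bearing centre spatially as in 10) | COc1cc([C@@H]2Oc3c(OC)cc(Br)cc3C2=C=O)ccc1O[Si](C(C)C)(C(C)C)C(C)C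
F4 | step 6 | methyl (2R,3S)-5-bromo-7-methoxy-2-[3-methoxy-4-(triisopropylsilyloxy)phenyl]-2,3-dihydro-1-benzofuran-3-carboxylate (2,3-cis epimer of 15) | COc1cc([C@@H]2Oc3c(OC)cc(Br)cc3[C@@H]2C(=O)OC)ccc1O[Si](C(C)C)(C(C)C)C(C)C
F5 | step 5 | 3-methoxy-4-(triisopropylsilyloxy)benzaldehyde | COc1cc(C=O)ccc1O[Si](C(C)C)(C(C)C)C(C)C
F6 | step 5 | (E)-1-(5-bromo-2-hydroxy-3-methoxyphenyl)-3-[3-methoxy-4-(triisopropylsilyloxy)phenyl]prop-2-en-1-one | COc1cc(/C=C/C(=O)c2cc(Br)cc(OC)c2O)ccc1O[Si](C(C)C)(C(C)C)C(C)C
F7 | step 5 | racemic 6-bromo-8-methoxy-2-[3-methoxy-4-(triisopropylsilyloxy)phenyl]-2,3-dihydro-4H-chromen-4-one | COc1cc(C2Oc3c(OC)cc(Br)cc3C(=O)C2)ccc1O[Si](C(C)C)(C(C)C)C(C)C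
F8 | step 5 | (2S,4S)-6-bromo-8-methoxy-2-[3-methoxy-4-(triisopropylsilyloxy)phenyl]-3,4-dihydro-2H-chromen-4-ol (2,4-cis) | COc1cc([C@H]2Oc3c(OC)cc(Br)cc3[C@@H](O)C2)ccc1O[Si](C(C)C)(C(C)C)C(C)C
F9 | step 10 | 2-[(E)-2-[3,5-bis(tert-butyldimethylsilyloxy)phenyl]ethenyl]-4,4,5,5-tetramethyl-1,3,2-dioxaborolane | CC1(C)OB(/C=C/c2cc(O[Si](C)(C)C(C)(C)C)cc(O[Si](C)(C)C(C)(C)C)c2)OC1(C)C
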